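The route rests on disconnecting C1–C7a, the bond joining the two methyl-bearing quaternary carbons of the five-membered ring, beside the C7 carbinol. With C3a written as a ketone, C3a=O/C7a/C7–OH is a β-hydroxy ketone, the imprint of a semipinacol shift. The precursor is a 1-(trans-epoxyalkyl)cyclobutanol in which C1 is a ring carbon of the strained four-membered ring. It already carries the side chain (silyl ether), a silyl-protected C5 carbinol and the complete 7-oxabicyclo[2.2.1]heptane arm. One Lewis-acid step moves C1 from the carbinol carbon to the tertiary epoxide carbon, expands cyclobutane to cyclopentanone, fixes C7a and releases the C7 hydroxyl. The six-membered ring is closed later at C4=C5.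

Key step: step 16

Remarks on the chemistry (one line each)
- Numbering and shorthand: indane numbering for the core (C1–C7a); C1′–C6′/O7′ for the oxabicycle; "arm CH2" joins C5 to C1′; Ox = 3,3-dimethyl-7-oxabicyclo[2.2.1]heptan-1-yl with the absolute configuration made in step 2 (C4′ S).
- Assumption: (R)-3,3′-Br2-BINOL is taken to induce the same sense as with aryl methyl ketones (large group equatorial, 2R carbinol); if the sense is opposite, the (S)-catalyst is used.
- Assumption: the C5 carbinol forms as an epimer mixture. It is carried unassigned because step 20 turns it into the ketone.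
- Side chain: it is carried as CH2CH2OTBDPS. An ester would compete for the alkenyllithium, and the cis tertiary alkoxide would close a δ-lactone onto it, blocking the carbinol needed in step 16.
- C5: it is carried as a TES-protected carbinol, not a ketal. A ketal oxygen can reach the C7a cation through a five-membered ring and is itself ionised by Lewis acids, and making it needs an isomerisation-prone β,γ-alkynyl ketone.
- C1: induction from CH(CH3)(CH2R) on an adjacent, epimerisable methyl ketone is weak. C1 and the side-chain centre are therefore set together in a closed transition state and relayed by a stereospecific ring enlargement.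
- Epoxide face: with the carbinol configuration that C1 enforces, a hydroxyl-directed oxidant would deliver oxygen to the face giving the wrong C7a/C7 pair. Reagent control is used instead, and it coincides with the sterically open face.
- Ring closure: the C5 ketone has two β-leaving groups (C7–OSi and the C1′ ether oxygen), so a strongly basic ester-enolate aldol is replaced by a near-neutral dienamine aldol of an aldehyde.
- Minor enantiomers of either fragment become separable diastereomers at 28.

Step 1
Reactants: 1 myrcene
Product: 2 (3S)-2,2-dimethyl-3-(3-methylidenepent-4-en-1-yl)oxirane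
Conditions: ent-Shi ketone (L-fructose series, 25 mol %), Oxone, K2CO3, Bu4NHSO4, MeCN–DMM/aq. borate–EDTA buffer, −10 → 0 °C
Reagents that add atoms: Oxone (potassium peroxymonosulfate), [K+].[O-]S(=O)(=O)OO
Why: Shi asymmetric epoxidation, in which the chiral dioxirane attacks the electron-rich trisubstituted alkene much faster than the terminal diene, and the L-series ketone delivers oxygen to the face that gives the S epoxide carbon (future C4′).

Step 2
Reactants: 2 (S)-epoxymyrcene
Product: 3 (1R,4S)-1-ethenyl-3,3-dimethyl-7-oxabicyclo[2.2.1]heptane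
Conditions: BF3·OEt2 (15 mol %), CH2Cl2, −78 °C; Et3N quench
Reagents that add atoms: none
Why: Epoxide-initiated cation–olefin cyclisation: the epoxide opens at its tertiary carbon, the diene CH2 closes the cyclohexane, and the boron-bound alkoxide captures the allyl cation across the ring at its tertiary end; C4′ keeps its C–O bond (retention) and the bridge then dictates C1′.

Step 3
Reactants: 3 vinyl oxabicycle
Product: 5 2-[(1R,4S)-3,3-dimethyl-7-oxabicyclo[2.2.1]heptan-1-yl]ethan-1-ol, via B-alkyl-9-BBN adduct 4 (not isolated)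
Conditions: 9-BBN, THF, 0 °C → rt; NaOH, H2O2, 0 °C
Reagents that add atoms: hydrogen peroxide, OO
Why: Hydroboration–oxidation, in which the bulky borane places boron only on the terminal carbon of a vinyl group attached to a quaternary centre, giving the arm CH2–C5 unit.

Step 4
Reactants: 5 primary alcohol
Product: 6 2-[(1R,4S)-3,3-dimethyl-7-oxabicyclo[2.2.1]heptan-1-yl]acetaldehyde
Conditions: Dess–Martin periodinane, CH2Cl2, 0 °C → rt
Reagents that add atoms: none
Why: Dess–Martin oxidation stops at the aldehyde and, being non-basic, avoids β-elimination of the bridging ether oxygen.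

Step 5
Reactants: 6 aldehyde; 7 but-2-yne
Product: 10 1-Ox-hex-4-yn-2-ol (C5 epimers), via 1-lithiobut-2-yne 8 (not isolated), via allenyltitanium triisopropoxide 9 (not isolated)
Conditions: 7, t-BuLi, THF, −78 → 0 °C; Ti(OiPr)4, −78 °C; then 6, −78 °C
Reagents that add atoms: none
Why: Propargylic lithiation and transmetalation give an allenyltitanium reagent that adds by SE2′ through its CH2 terminus, so only the homopropargylic alcohol forms (zinc or indium reagents from 1-bromobut-2-yne favour the allenic alcohol); the uncontrolled C5 centre is erased in step 20.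

Step 6
Reactants: 10 homopropargylic alcohol
Product: 11 triethylsilyl ether of 10
Conditions: TESCl, imidazole, CH2Cl2, 0 °C → rt
Reagents that add atoms: chlorotriethylsilane, CC[Si](Cl)(CC)CC
Why: Standard silylation, with TES chosen because it can later be removed beside TBS and TBDPS and is a poor nucleophile toward a cation at C7a.

Step 7
Reactants: 11 alkyne
Product: 13 (4E)-5-iodo-1-Ox-hex-4-en-2-yl triethylsilyl ether, via alkenylzirconocene chloride 12 (not isolated)
Conditions: Cp2Zr(H)Cl (2 equiv), THF, rt → 40 °C; I2, 0 °C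
Reagents that add atoms: iodine, II
Why: Hydrozirconation–iodination with the Schwartz reagent: syn H–Zr addition is equilibrated by excess reagent toward the less hindered methyl-bearing carbon, and iodinolysis with retention gives the E iodide with iodine on future C7a.

Step 8
Reactants: 14 cyclopropyl phenyl sulfide; 15 N-methoxy-N-methylacetamide
Product: 17 1-[1-(phenylsulfanyl)cyclopropyl]ethan-1-one, via 1-lithiocyclopropyl phenyl sulfide 16 (not isolated)
Conditions: 14, n-BuLi, THF, 0 °C; 15, −78 → 0 °C
Reagents that add atoms: none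
Why: Sulfur-assisted α-lithiation of the cyclopropane followed by Weinreb ketone synthesis, whose chelated tetrahedral intermediate prevents over-addition.

Step 9
Reactants: 18 (E)-but-2-ene; 19 triisopropyl borate
Product: 21 diisopropyl (E)-but-2-en-1-ylboronate, via (E)-crotylpotassium 20 (not isolated)
Conditions: n-BuLi, KOt-Bu, THF, −78 → −50 °C; 19, −78 °C; HCl (2 equiv, Et2O); stock solution in toluene
Reagents that add atoms: none
Why: Schlosser-base metalation keeps the E geometry at low temperature, and boration followed by acid release of the ate complex gives the configurationally defined crotylboronate.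

Step 10
Reactants: 17 methyl ketone; 21 (E)-crotylboronate
Product: 22 (2R,3R)-3-methyl-2-[1-(phenylsulfanyl)cyclopropyl]pent-4-en-2-ol
Conditions: (R)-3,3′-Br2-BINOL (15 mol %), PhCF3–toluene, −35 °C; aqueous work-up
Reagents that add atoms: none
Why: BINOL-catalysed asymmetric crotylboration of a methyl ketone through a closed Zimmerman–Traxler chair: the E-crotyl geometry with the bulky thiocyclopropyl group equatorial gives the anti pair, and the boron-bound chiral diol selects the ketone face, so the carbinol carbon (future C1) and the side-chain CH(CH3) are both set here.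

Step 11
Reactants: 22 homoallylic alcohol
Product: 24 (3R,4R)-3-methyl-4-[1-(phenylsulfanyl)cyclopropyl]pentane-1,4-diol, via B-alkyl-9-BBN adduct 23 (not isolated)
Conditions: 9-BBN (2.5 equiv), THF, 0 °C → rt; NaOH, H2O2, 0 °C, short contact
Reagents that add atoms: hydrogen peroxide, OO
Why: Hydroboration–oxidation turns the vinyl group into the CH2CH2OH precursor of CH2CO2H, since cold alkaline peroxide oxidises C–B bonds faster than an aryl sulfide.

Step 12
Reactants: 24 diol
Product: 25 (2R,3R)-5-(tert-butyldiphenylsilyloxy)-3-methyl-2-[1-(phenylsulfanyl)cyclopropyl]pentan-2-ol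
Conditions: TBDPSCl, imidazole, CH2Cl2, 0 °C
Reagents that add atoms: tert-butyl(chloro)diphenylsilane, CC(C)(C)[Si](Cl)(c1ccccc1)c1ccccc1
Why: Selective silylation of the primary alcohol (the crowded tertiary carbinol is inert), using an acid- and organolithium-stable group that also stops the oxygen from trapping the cation of step 13.

Step 13
Reactants: 25 cyclopropylcarbinol
Product: 26 (2S)-2-[(2R)-4-(tert-butyldiphenylsilyloxy)butan-2-yl]-2-methylcyclobutan-1-one
Conditions: TsOH·H2O (20 mol %), wet toluene, 50 °C
Reagents that add atoms: water, O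
Why: Acid-induced ring enlargement of a 1-(arylthio)cyclopropylcarbinol (sulfur-assisted cyclopropylcarbinyl-to-cyclobutyl semipinacol shift): the cyclopropane bond anti to the departing water migrates as it leaves, converting the carbinol carbon with inversion into quaternary C1, and hydrolysis of the thionium ion gives the ketone.

Step 14
Reactants: 13 (E)-alkenyl iodide; 26 cyclobutanone
Product: 28 (1R,2S)-1-[(2E)-5-(triethylsilyloxy)-6-Ox-hex-2-en-2-yl]-2-methyl-2-[(2R)-4-(tert-butyldiphenylsilyloxy)butan-2-yl]cyclobutan-1-ol (alkenyl cis to the ring methyl), via alkenyllithium 27 (not isolated)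
Conditions: 13, t-BuLi (2.0 equiv), Et2O, −78 °C; then 26, −78 → −40 °C; aqueous quench
Reagents that add atoms: none
Why: Iodine–lithium exchange with retention of alkene geometry and 1,2-addition to the strained, poorly enolisable cyclobutanone, with attack anti to the branched C1 substituent; the resulting carbinol centre is erased in step 16.

Step 15
Reactants: 28 allylic cyclobutanol
Product: 29 epoxy alcohol: 28 with the C7a=C7 alkene converted into the trans-epoxide (C7a S, C7 R)
Conditions: Shi ketone (D-fructose series, 40 mol %), Oxone, K2CO3, Bu4NHSO4, MeCN–DMM/aq. borate–EDTA buffer (pH ≈ 10.5), 0 °C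
Reagents that add atoms: Oxone (potassium peroxymonosulfate), [K+].[O-]S(=O)(=O)OO
Why: Shi asymmetric epoxidation of an (E)-trisubstituted alkene: the D-series dioxirane attacks the face needed for C7a/C7, which is also the open face opposite the hydroxyl and the side chain, whereas a vanadium or peracid oxidant bound to the hydroxyl would be steered by A(1,2) strain with the C7a methyl to the other face.

Step 16
Reactants: 29 epoxy alcohol
Product: 30 (2R,3S)-2-[(1R)-1-hydroxy-3-(triethylsilyloxy)-4-Ox-butyl]-2,3-dimethyl-3-[(2R)-4-(tert-butyldiphenylsilyloxy)butan-2-yl]cyclopentan-1-one (core: C1 S, C7a R, C7 R)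
Conditions: ZnBr2 (20 mol %), CH2Cl2, −20 → 0 °C
Reagents that add atoms: none
Why: Zinc binds the epoxide oxygen and the neighbouring hydroxyl, the C7a–O bond stretches at the tertiary carbon, and the C1–C3a σ-bond lying anti-periplanar to it shifts to C7a while the carbinol carbon becomes the C3a ketone; this is the known semipinacol rearrangement of a tertiary α-hydroxy epoxide in its cyclobutanol-to-cyclopentanone form. The five-membered ring arises by ring enlargement (1,2-alkyl shift, four to five) rather than by cyclisation, driven by roughly 20 kcal/mol of strain release plus carbonyl formation, which pays for joining two quaternary carbons. C7a is the only new stereocentre and forms with inversion, so the epoxide configuration from step 15 controls it, while C1 migrates with retention and C7 keeps its C–O bond, placing the C7 hydroxyl trans to the C7a methyl. The selectivity required is migration of C1 rather than C3, and the fully substituted C1 is the better σ-donor, with its shift also relieving the crowding at the C1–C3a bond. Competing internal nucleophiles are designed out, since the side-chain and C5 oxygens are bulky silyl ethers rather than an ester or a ketal. The β-hydroxy ketone is kept cold and silylated at once to avoid retro-aldol cleavage.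

Step 17
Reactants: 30 β-hydroxy ketone
Product: 31 C7 tert-butyldimethylsilyl ether of 30
Conditions: TBSOTf, 2,6-lutidine, CH2Cl2, −78 → 0 °C
Reagents that add atoms: tert-butyldimethylsilyl triflate, CC(C)(C)[Si](C)(C)OS(=O)(=O)C(F)(F)F
Why: Silyl triflate silylation of the hindered neopentyl carbinol under non-nucleophilic base blocks retro-aldol cleavage in the enolisation that follows.

Step 18
Reactants: 31 ketone
Product: 33 C3a enol triflate (C3=C3a), via potassium enolate 32 (not isolated)
Conditions: KHMDS, THF, −78 °C; PhNTf2, −78 → 0 °C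
Reagents that add atoms: N-phenylbis(trifluoromethanesulfonimide), FC(F)(F)S(=O)(=O)N(c1ccccc1)S(=O)(=O)C(F)(F)F
Why: Enolisation can only go toward C3 because C7a is quaternary, so O-triflation gives a single enol triflate and the C7 silyloxy group has no enolate next to it from which to be expelled.

Step 19
Reactants: 33 enol triflate; 34 (E)-2-(2-ethoxyethenyl)-4,4,5,5-tetramethyl-1,3,2-dioxaborolane
Product: 36 C5-hydroxy aldehyde (C3a–CH2–CHO; C7 OTBS and side-chain OTBDPS retained), via dienol ethyl ether 35 (not isolated)
Conditions: Pd(dppf)Cl2 (5 mol %), K3PO4, THF–H2O, 50 °C; extractive work-up; crude 35, 1 M HCl (cat.), THF, 0 °C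
Reagents that add atoms: water, O
Why: Suzuki–Miyaura coupling of a cyclopentenyl triflate next to a quaternary carbon (the steroid 17-enol triflate situation) installs C4 and the future carboxyl carbon, and dilute acid then hydrolyses the enol ether and the labile TES ether while TBS and TBDPS stay; any double-bond isomer of the aldehyde converges in step 21.

Step 20
Reactants: 36 hydroxy aldehyde
Product: 37 C5-keto aldehyde
Conditions: Dess–Martin periodinane, CH2Cl2, 0 °C → rt
Reagents that add atoms: none
Why: Dess–Martin oxidation of the secondary alcohol is neutral enough to spare the aldehyde and both β-oxygen substituents of the new ketone, and it merges the two C5 epimers.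

Step 21
Reactants: 37 keto aldehyde
Product: 38 (1S,7R,7aS)-7-(tert-butyldimethylsilyloxy)-1-[(2R)-4-(tert-butyldiphenylsilyloxy)butan-2-yl]-1,7a-dimethyl-5-(Ox-methyl)-2,6,7,7a-tetrahydro-1H-indene-4-carbaldehyde
Conditions: piperidine (30 mol %), AcOH (30 mol %), toluene, 4 Å MS, 40–60 °C
Reagents that add atoms: none
Why: Amine-catalysed intramolecular aldol condensation: the dienamine of the aldehyde attacks the C5 ketone through C4 to close the six-membered ring and loses water to give the C4=C5 enal, in a near-neutral medium where the hindered ketone is hardly enolised, so neither β-oxygen is expelled.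

Step 22
Reactants: 38 bis-silyl dienal
Product: 39 diol dienal (free C7 hydroxyl and side-chain CH2CH2OH)
Conditions: HF·pyridine, pyridine–THF, 0 °C → rt
Reagents that add atoms: none
Why: Fluoride desilylation in a buffered, non-basic medium removes both silyl groups without vinylogous β-elimination at C6/C7 and without opening the bicyclic ether.

Step 23
Reactants: 39 diol dienal
Product: 41 target diacid CNP0085464.1, via dialdehyde 40 (not isolated)
Conditions: TEMPO (10 mol %), PhI(OAc)2, CH2Cl2, rt; then t-BuOH–H2O, 2-methylbut-2-ene, NaClO2, NaH2PO4, rt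
Reagents that add atoms: sodium chlorite, [Na+].[O-]Cl=O
Why: The oxoammonium oxidation takes the primary alcohol and leaves the neopentyl C7 carbinol, and one Pinnick oxidation with a chlorine scavenger then converts both aldehydes into the two carboxylic acids without touching the diene.

Compound list
1 | myrcene | C=CC(=C)CCC=C(C)C | starting material
2 | (3S)-2,2-dimethyl-3-(3-methylidenepent-4-en-1-yl)oxirane | C=CC(=C)CC[C@@H]1OC1(C)C | intermediate
3 | (1R,4S)-1-ethenyl-3,3-dimethyl-7-oxabicyclo[2.2.1]heptane | C=C[C@]12CC[C@H](O1)C(C)(C)C2 | intermediate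
4 | B-(2-Ox-ethyl)-9-borabicyclo[3.3.1]nonane | B1(CC[C@]34CC[C@H](O3)C(C)(C)C4)C2CCCC1CCC2 | intermediate
5 | 2-Ox-ethan-1-ol | OCC[C@]12CC[C@H](O1)C(C)(C)C2 | intermediate
6 | 2-Ox-acetaldehyde | O=CC[C@]12CC[C@H](O1)C(C)(C)C2 | intermediate
7 | but-2-yne | CC#CC | starting material
8 | 1-lithiobut-2-yne | [Li]CC#CC | intermediate
9 | (buta-2,3-dien-2-yl)titanium triisopropoxide | C=C=C(C)[Ti](OC(C)C)(OC(C)C)OC(C)C | intermediate
10 | 1-Ox-hex-4-yn-2-ol (C5 epimers) | CC#CCC(O)C[C@]12CC[C@H](O1)C(C)(C)C2 | intermediate
11 | triethylsilyl ether of 10 | CC#CCC(O[Si](CC)(CC)CC)C[C@]12CC[C@H](O1)C(C)(C)C2 | intermediate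
12 | (E)-alkenylzirconocene chloride (Zr on C7a) | C/C(=C\CC(O[Si](CC)(CC)CC)C[C@]12CC[C@H](O1)C(C)(C)C2)[Zr](Cl)(C1C=CC=C1)C1C=CC=C1 | intermediate
13 | (4E)-5-iodo-1-Ox-hex-4-en-2-yl triethylsilyl ether | C/C(I)=C\CC(O[Si](CC)(CC)CC)C[C@]12CC[C@H](O1)C(C)(C)C2 | intermediate
14 | cyclopropyl phenyl sulfide | C1CC1Sc1ccccc1 | starting material
15 | N-methoxy-N-methylacetamide | CC(=O)N(C)OC | starting material
16 | 1-lithiocyclopropyl phenyl sulfide | [Li]C1(CC1)Sc1ccccc1 | intermediate
17 | 1-[1-(phenylsulfanyl)cyclopropyl]ethan-1-one | CC(=O)C1(CC1)Sc1ccccc1 | intermediate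
18 | (E)-but-2-ene | C/C=C/C | starting material
19 | triisopropyl borate | CC(C)OB(OC(C)C)OC(C)C | starting material
20 | (E)-crotylpotassium | C/C=C/C[K] | intermediate
21 | diisopropyl (E)-but-2-en-1-ylboronate | C/C=C/CB(OC(C)C)OC(C)C | intermediate
22 | (2R,3R)-3-methyl-2-[1-(phenylsulfanyl)cyclopropyl]pent-4-en-2-ol | C[C@H](C=C)[C@@](C)(O)C1(CC1)Sc1ccccc1 | intermediate
23 | B-alkyl-9-BBN adduct of 22 | C[C@H](CCB1C2CCCC1CCC2)[C@@](C)(O)C1(CC1)Sc1ccccc1 | intermediate
24 | (3R,4R)-3-methyl-4-[1-(phenylsulfanyl)cyclopropyl]pentane-1,4-diol | C[C@H](CCO)[C@@](C)(O)C1(CC1)Sc1ccccc1 | intermediate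
25 | primary TBDPS ether of 24 | C[C@H](CCO[Si](c5ccccc5)(c6ccccc6)C(C)(C)C)[C@@](C)(O)C1(CC1)Sc1ccccc1 | intermediate
26 | (2S)-2-[(2R)-4-(TBDPS-oxy)butan-2-yl]-2-methylcyclobutan-1-one | C[C@H](CCO[Si](c5ccccc5)(c6ccccc6)C(C)(C)C)[C@]1(C)CCC1=O | intermediate
27 | (E)-alkenyllithium from 13 | C/C([Li])=C\CC(O[Si](CC)(CC)CC)C[C@]12CC[C@H](O1)C(C)(C)C2 | intermediate
28 | (1R,2S)-1-[(E)-alkenyl]cyclobutanol | C[C@H](CCO[Si](c5ccccc5)(c6ccccc6)C(C)(C)C)[C@]1(C)CC[C@@]1(O)/C(C)=C/CC(O[Si](CC)(CC)CC)C[C@]34CC[C@H](O3)C(C)(C)C4 | intermediate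
29 | 1-(trans-epoxyalkyl)cyclobutanol (key-step precursor) | C[C@H](CCO[Si](c5ccccc5)(c6ccccc6)C(C)(C)C)[C@]1(C)CC[C@@]1(O)[C@@]2(C)O[C@@H]2CC(O[Si](CC)(CC)CC)C[C@]34CC[C@H](O3)C(C)(C)C4 | intermediate
30 | β-hydroxy cyclopentanone (key-step product) | C[C@H](CCO[Si](c5ccccc5)(c6ccccc6)C(C)(C)C)[C@]1(C)CCC(=O)[C@@]1(C)[C@H](O)CC(O[Si](CC)(CC)CC)C[C@]34CC[C@H](O3)C(C)(C)C4 | intermediate
31 | C7 TBS ether of 30 | C[C@H](CCO[Si](c5ccccc5)(c6ccccc6)C(C)(C)C)[C@]1(C)CCC(=O)[C@@]1(C)[C@H](O[Si](C)(C)C(C)(C)C)CC(O[Si](CC)(CC)CC)C[C@]34CC[C@H](O3)C(C)(C)C4 | intermediate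
32 | potassium C3=C3a enolate of 31 | [K+].C[C@H](CCO[Si](c5ccccc5)(c6ccccc6)C(C)(C)C)[C@]1(C)CC=C([O-])[C@@]1(C)[C@H](O[Si](C)(C)C(C)(C)C)CC(O[Si](CC)(CC)CC)C[C@]34CC[C@H](O3)C(C)(C)C4 | intermediate
33 | C3a enol triflate | C[C@H](CCO[Si](c5ccccc5)(c6ccccc6)C(C)(C)C)[C@]1(C)CC=C(OS(=O)(=O)C(F)(F)F)[C@@]1(C)[C@H](O[Si](C)(C)C(C)(C)C)CC(O[Si](CC)(CC)CC)C[C@]34CC[C@H](O3)C(C)(C)C4 | intermediate
34 | (E)-2-(2-ethoxyethenyl)-4,4,5,5-tetramethyl-1,3,2-dioxaborolane | CCO/C=C/B1OC(C)(C)C(C)(C)O1 | starting material
35 | dienol ethyl ether | C[C@H](CCO[Si](c5ccccc5)(c6ccccc6)C(C)(C)C)[C@]1(C)CC=C(/C=C/OCC)[C@@]1(C)[C@H](O[Si](C)(C)C(C)(C)C)CC(O[Si](CC)(CC)CC)C[C@]34CC[C@H](O3)C(C)(C)C4 | intermediate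
36 | C5-hydroxy aldehyde (C5 epimers) | C[C@H](CCO[Si](c5ccccc5)(c6ccccc6)C(C)(C)C)[C@]1(C)CC=C(CC=O)[C@@]1(C)[C@H](O[Si](C)(C)C(C)(C)C)CC(O)C[C@]34CC[C@H](O3)C(C)(C)C4 | intermediate
37 | C5-keto aldehyde | C[C@H](CCO[Si](c5ccccc5)(c6ccccc6)C(C)(C)C)[C@]1(C)CC=C(CC=O)[C@@]1(C)[C@H](O[Si](C)(C)C(C)(C)C)CC(=O)C[C@]34CC[C@H](O3)C(C)(C)C4 | intermediate
38 | bis-silyl bicyclic dienal | C[C@H](CCO[Si](c5ccccc5)(c6ccccc6)C(C)(C)C)[C@]1(C)CC=C2C(C=O)=C(C[C@]34CC[C@H](O3)C(C)(C)C4)C[C@@H](O[Si](C)(C)C(C)(C)C)[C@]21C | intermediate
39 | diol dienal | C[C@H](CCO)[C@]1(C)CC=C2C(C=O)=C(C[C@]34CC[C@H](O3)C(C)(C)C4)C[C@@H](O)[C@]21C | intermediate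
40 | dialdehyde | C[C@H](CC=O)[C@]1(C)CC=C2C(C=O)=C(C[C@]34CC[C@H](O3)C(C)(C)C4)C[C@@H](O)[C@]21C | intermediate
41 | CNP0085464.1 | C[C@H](CC(=O)O)[C@]1(C)CC=C2C(C(=O)O)=C(C[C@]34CC[C@H](O3)C(C)(C)C4)C[C@@H](O)[C@]21C | target

Total step count: 23
Longest linear sequence: 17 (steps 1–7, then 14–23)

Steps most likely to fail

1. Step 16.
- What may go wrong: migration of the ring CH2 (C3) instead of C1; isomerisation of the epoxide to an allylic alcohol by proton loss from the C7a methyl; retro-aldol cleavage of the product on the Lewis acid.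
- Fallback: it sets out from 29 and gives up hydroxyl-assisted catalysis. The carbinol is capped (TMSOTf, 2,6-lutidine, −78 °C) as the trimethylsilyl ether of 29 F1. F1 is then rearranged as an epoxy silyl ether with the bulky, non-chelating aluminium Lewis acid MABR (or TiCl4) in CH2Cl2 at −78 °C. The silyloxy group pushes harder, and the aluminium reagent can only ionise the tertiary C7a–O bond. A mildly acidic work-up removes the trimethylsilyl group and the route is rejoined at 30.

2. Step 2.
- What may go wrong: a hydride shift to the acyclic ketone; proton loss to cyclohexenols; re-ionisation of the tertiary allylic ether; oligomerisation of the diene.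
- Fallback: it sets out from 1 and removes the diene before the cation chemistry. The monosubstituted vinyl group is hydroborated first (disiamylborane, then NaOH/H2O2) to 7-methyl-3-methylideneoct-6-en-1-ol F2. This is silylated to its TBDPS ether F3 and epoxidised with the same L-series ketone to the (S)-epoxide F4. The Lewis-acid cyclisation then passes through a plain tertiary cation and gives the non-allylic, acid-robust bicyclic ether F5. TBAF returns the route to 5.

3. Step 21.
- What may go wrong: loss of the C7 silyloxy group or opening of the oxabicycle by β-elimination from the C5 ketone; attack of the dienamine through C3; incomplete dehydration.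
- Fallback: it sets out from 33 and replaces amine catalysis by a Lewis-acid (Mukaiyama-type) closure. The Suzuki product 35 is isolated this time, and its TES group alone is removed with buffered fluoride (TBAF/AcOH, 0 °C) to give the C5 alcohol with the enol ether intact F6. TPAP/NMO oxidation gives the keto dienol ether F7. BF3·OEt2 at −78 °C then lets the enol ether carbon C4 add to the activated ketone, and loss of ethanol and water on work-up gives the enal, rejoining the route at 38.

Further compounds
F1 | step 16 | trimethylsilyl ether of 29 | C[C@H](CCO[Si](c5ccccc5)(c6ccccc6)C(C)(C)C)[C@]1(C)CC[C@@]1(O[Si](C)(C)C)[C@@]2(C)O[C@@H]2CC(O[Si](CC)(CC)CC)C[C@]34CC[C@H](O3)C(C)(C)C4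
F2 | step 2 | 7-methyl-3-methylideneoct-6-en-1-ol | C=C(CCO)CCC=C(C)C
F3 | step 2 | TBDPS ether of F2 | C=C(CCO[Si](c1ccccc1)(c1ccccc1)C(C)(C)C)CCC=C(C)C
F4 | step 2 | (S)-6,7-epoxide of F3 | C=C(CCO[Si](c1ccccc1)(c1ccccc1)C(C)(C)C)CC[C@@H]1OC1(C)C
F5 | step 2 | TBDPS ether of 5 | CC(C)(C)[Si](OCC[C@]12CC[C@H](O1)C(C)(C)C2)(c1ccccc1)c1ccccc1
F6 | step 21 | C5 alcohol with dienol ethyl ether intact | C[C@H](CCO[Si](c5ccccc5)(c6ccccc6)C(C)(C)C)[C@]1(C)CC=C(/C=C/OCC)[C@@]1(C)[C@H](O[Si](C)(C)C(C)(C)C)CC(O)C[C@]34CC[C@H](O3)C(C)(C)C4
F7 | step 21 | C5 ketone with dienol ethyl ether intact | C[C@H](CCO[Si](c5ccccc5)(c6ccccc6)C(C)(C)C)[C@]1(C)CC=C(/C=C/OCC)[C@@]1(C)[C@H](O[Si](C)(C)C(C)(C)C)CC(=O)C[C@]34CC[C@H](O3)C(C)(C)C4
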